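**Plan**
- Target 13 is (3S)-2'-hydroxy-4',7-dimethoxy-6-prenylisoflavanone. Its one stereocentre, C3, is alpha to the C4 ketone and benzylic to ring B. The retrosynthesis cuts C3–C4 first, then O1–C2, then C6–prenyl.
- Enabling feature: the free 2'-OH of ring B is ortho to C1', the carbon that bears C3, and the 4'-OMe is para to it. C3 can therefore become the exocyclic carbon of an o-quinone methide (ring B briefly dearomatised), an enone acceptor that the O1–C2 tether holds near the ring-A formyl carbon C4.
- Key event: a chiral triazolylidene reverses the polarity of the ring-A aldehyde, and the resulting acyl anion carbon adds to C3 in an intramolecular Stetter-type closure. Two electrophilic carbons are joined, ring C closes, ring B rearomatises and the 2'-OH is set free.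
- Forward order: ring-A aldehyde 4 comes from 1 by iodination and Stille prenylation, and ring-B bromoketone 7 comes from paeonol 5. Ether union and redox adjustment give the racemic silyl ether/benzylic acetate 11, and ring C is formed last.
- Stereochemistry: both enantiomers of 11 collapse to the planar methide 12, and the catalyst chooses the face (stereoconvergent). The silyl and acetate helpers leave in the same flask, so nothing follows the stereodefining step.

Key step: step 9

Assumption: isoflavanone numbering is used (O1, C2, C3, C4, ring A C4a–C8a, ring B C1'–C6'). The sense of induction is assigned by analogy with the (E)-enoate Stetter cyclisation. Both antipodes of the triazolium salt are commercial, so the antipode that delivers (3S) is the one meant.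

Step 1
Reactants: 1 2-hydroxy-4-methoxybenzaldehyde
Product: 2 2-hydroxy-5-iodo-4-methoxybenzaldehyde
Conditions: NIS (1.05 equiv), TFA (10 mol %), MeCN, rt
Reagents that add atoms: N-iodosuccinimide, O=C1CCC(=O)N1I
Why: Electrophilic aromatic iodination should go to C5, which is para to the phenol, ortho to the methoxy group and less crowded than C3 between the two oxygens.

Step 2
Reactants: 2 2-hydroxy-5-iodo-4-methoxybenzaldehyde; 3 tributyl(3-methylbut-2-en-1-yl)stannane
Product: 4 2-hydroxy-4-methoxy-5-(3-methylbut-2-en-1-yl)benzaldehyde
Conditions: Pd(PPh3)4 (5 mol %), DMF, 90 °C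
Reagents that add atoms: none
Why: The Stille coupling tolerates the free phenol and the aldehyde, and reductive elimination from the prenylpalladium intermediate at its less hindered terminus should give the linear prenyl arene.

Step 3
Reactants: 5 paeonol (1-(2-hydroxy-4-methoxyphenyl)ethan-1-one)
Product: 6 bis-silyl derivative of paeonol (aryl TBS ether and TBS enol ether)
Conditions: TBSOTf (2.3 equiv), Et3N (3 equiv), CH2Cl2, 0 °C to rt
Reagents that add atoms: tert-butyldimethylsilyl triflate, CC(C)(C)[Si](C)(C)OS(=O)(=O)C(F)(F)F
Why: Silyl triflate with an amine base silylates the chelated phenol and soft-enolises the methyl ketone in one operation, which installs the later fluoride trigger on ring B and activates the methyl group for monobromination.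

Step 4
Reactants: 6 bis-silyl derivative of paeonol
Product: 7 2-bromo-1-[2-(tert-butyldimethylsilyloxy)-4-methoxyphenyl]ethan-1-one
Conditions: NBS (1.0 equiv), THF, −78 to 0 °C; aq NaHCO3 work-up
Reagents that add atoms: N-bromosuccinimide, O=C1CCC(=O)N1Br
Why: Electrophilic alpha-bromination of a silyl enol ether outruns ring bromination and liberates no HBr, so the aryl silyl ether survives and only one bromine enters.

Step 5
Reactants: 4 2-hydroxy-4-methoxy-5-(3-methylbut-2-en-1-yl)benzaldehyde; 7 2-bromo-1-[2-(tert-butyldimethylsilyloxy)-4-methoxyphenyl]ethan-1-one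
Product: 8 2-{2-[2-(tert-butyldimethylsilyloxy)-4-methoxyphenyl]-2-oxoethoxy}-4-methoxy-5-(3-methylbut-2-en-1-yl)benzaldehyde
Conditions: K2CO3 (1.2 equiv), acetone, 0 °C to rt, stopped when 7 is consumed
Reagents that add atoms: none
Why: The Williamson ether synthesis with a highly reactive phenacyl bromide runs at room temperature with a weak base, conditions under which 2-(phenacyloxy)benzaldehydes can be isolated before Rap–Stoermer condensation sets in.

Step 6
Reactants: 8 keto aldehyde
Product: 9 rac-1-[2-(tert-butyldimethylsilyloxy)-4-methoxyphenyl]-2-[2-(hydroxymethyl)-5-methoxy-4-(3-methylbut-2-en-1-yl)phenoxy]ethan-1-ol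
Conditions: NaBH4 (excess), THF/MeOH, 0 °C; neutral work-up
Reagents that add atoms: none
Why: Borohydride reduction takes both carbonyl groups to alcohols, the carbinol centre is deliberately racemic because step 9 erases it, and the protic medium quenches the alkoxide before silyl migration can occur.

Step 7
Reactants: 9 racemic diol
Product: 10 rac-2-{2-[2-(tert-butyldimethylsilyloxy)-4-methoxyphenyl]-2-hydroxyethoxy}-4-methoxy-5-(3-methylbut-2-en-1-yl)benzaldehyde
Conditions: [Cu(MeCN)4]OTf (5 mol %), 2,2'-bipyridine (5 mol %), TEMPO (5 mol %), N-methylimidazole (10 mol %), air, MeCN, rt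
Reagents that add atoms: none
Why: The copper/TEMPO aerobic alcohol oxidation is sterically selective for primary over secondary alcohols, so only the electron-rich primary benzylic alcohol of ring A returns to the aldehyde while the alkene and silyl ether stay untouched.

Step 8
Reactants: 10 racemic hydroxy aldehyde
Product: 11 rac-1-[2-(tert-butyldimethylsilyloxy)-4-methoxyphenyl]-2-[2-formyl-5-methoxy-4-(3-methylbut-2-en-1-yl)phenoxy]ethyl acetate
Conditions: Ac2O (1.5 equiv), pyridine, DMAP (5 mol %), CH2Cl2, 0 °C; Et3N-deactivated silica
Reagents that add atoms: acetic anhydride, CC(=O)OC(C)=O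
Why: DMAP-catalysed acylation turns the secondary benzylic alcohol into the leaving group for methide release, and the beta-aryloxy substituent together with the silyl cap on the 2'-oxygen should keep the acetate from ionising before fluoride is added.

Step 9
Reactants: 11 racemic silyl ether acetate
Product: 13 (3S)-3-(2-hydroxy-4-methoxyphenyl)-7-methoxy-6-(3-methylbut-2-en-1-yl)chroman-4-one, via o-quinone methide aldehyde 12 (not isolated)
Conditions: (5aR,10bS)-2-(pentafluorophenyl)-5a,10b-dihydro-4H,6H-indeno[2,1-b][1,2,4]triazolo[4,3-d][1,4]oxazin-2-ium tetrafluoroborate (15 mol %), CsF (1.2 equiv), 18-crown-6 (1.2 equiv), 4 Å MS, THF (0.02 M), −20 °C; AcOH quench at −20 °C, neutral silica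
Reagents that add atoms: none
Why: Proposed new method: fluoride removes the silyl group of 11, the ring-B phenoxide expels acetate to give the planar E-configured o-quinone methide 12, the triazolylidene converts the ring-A formyl group into a Breslow enaminol (acyl anion at C4), this carbon adds to the exocyclic methide carbon C3, ring B rearomatises to the phenoxide, and proton transfer with loss of the carbene gives the C4 ketone and the free 2'-OH. The closest known reaction types are the enantioselective intramolecular Stetter reaction of salicylaldehyde-derived (E)-4-aryloxybut-2-enoates to 3-substituted chroman-4-ones, the intermolecular addition of thiazolium-derived acyl anion equivalents to fluoride-generated o-quinone methides, and carbene-catalysed annulations on o-quinone methides released by CsF and 18-crown-6; what is new is the intramolecular, enantioselective union of these on an alkyl-substituted o-quinone methide. Ring C closes in the 6-exo-trig mode, since the attacked C3=C1' bond lies outside the new six-membered ring made of C4, C4a, C8a, O1, C2 and C3. The C3 stereocentre is set under catalyst control, because the indane wall of the aminoindanol-derived carbene shields one face of the enaminol and the E-methide can present only one enantioface to it, so both enantiomers of 11 funnel through achiral 12 into (3S)-13. The step needs acylation at C3 to outrun tautomerisation of 12 to the 2-vinylphenol enol ether, dimerisation, and capture by acetate or free carbene, which is secured by the two-atom O1–C2 tether, by the para 4'-methoxy group that stabilises 12, by slow release at high dilution and by the irreversible rearomatisation. It also needs the acidic C3–H to stay untouched, which is secured because the overall equation leaves a neutral phenol, acetate is the strongest base that persists, the temperature is low and the run is quenched cold with AcOH.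

**Compound list**
1 | 2-hydroxy-4-methoxybenzaldehyde | COc1ccc(C=O)c(O)c1 | starting material
2 | 2-hydroxy-5-iodo-4-methoxybenzaldehyde | COc1cc(O)c(C=O)cc1I | intermediate
3 | tributyl(3-methylbut-2-en-1-yl)stannane | CCCC[Sn](CCCC)(CCCC)CC=C(C)C | starting material
4 | 2-hydroxy-4-methoxy-5-(3-methylbut-2-en-1-yl)benzaldehyde | COc1cc(O)c(C=O)cc1CC=C(C)C | intermediate
5 | paeonol, 1-(2-hydroxy-4-methoxyphenyl)ethan-1-one | CC(=O)c1ccc(OC)cc1O | starting material
6 | tert-butyl({1-[2-(tert-butyldimethylsilyloxy)-4-methoxyphenyl]ethenyl}oxy)dimethylsilane | C=C(O[Si](C)(C)C(C)(C)C)c1ccc(OC)cc1O[Si](C)(C)C(C)(C)C | intermediate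
7 | 2-bromo-1-[2-(tert-butyldimethylsilyloxy)-4-methoxyphenyl]ethan-1-one | COc1ccc(C(=O)CBr)c(O[Si](C)(C)C(C)(C)C)c1 | intermediate
8 | 2-{2-[2-(tert-butyldimethylsilyloxy)-4-methoxyphenyl]-2-oxoethoxy}-4-methoxy-5-(3-methylbut-2-en-1-yl)benzaldehyde | COc1ccc(C(=O)COc2cc(OC)c(CC=C(C)C)cc2C=O)c(O[Si](C)(C)C(C)(C)C)c1 | intermediate
9 | rac-1-[2-(tert-butyldimethylsilyloxy)-4-methoxyphenyl]-2-[2-(hydroxymethyl)-5-methoxy-4-(3-methylbut-2-en-1-yl)phenoxy]ethan-1-ol | COc1ccc(C(O)COc2cc(OC)c(CC=C(C)C)cc2CO)c(O[Si](C)(C)C(C)(C)C)c1 | intermediate
10 | rac-2-{2-[2-(tert-butyldimethylsilyloxy)-4-methoxyphenyl]-2-hydroxyethoxy}-4-methoxy-5-(3-methylbut-2-en-1-yl)benzaldehyde | COc1ccc(C(O)COc2cc(OC)c(CC=C(C)C)cc2C=O)c(O[Si](C)(C)C(C)(C)C)c1 | intermediate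
11 | rac-1-[2-(tert-butyldimethylsilyloxy)-4-methoxyphenyl]-2-[2-formyl-5-methoxy-4-(3-methylbut-2-en-1-yl)phenoxy]ethyl acetate | COc1ccc(C(OC(C)=O)COc2cc(OC)c(CC=C(C)C)cc2C=O)c(O[Si](C)(C)C(C)(C)C)c1 | intermediate
12 | 4-methoxy-2-[(2E)-2-(4-methoxy-6-oxocyclohexa-2,4-dien-1-ylidene)ethoxy]-5-(3-methylbut-2-en-1-yl)benzaldehyde (o-quinone methide, not isolated) | O=C1C=C(OC)C=C/C1=C\COc2cc(OC)c(CC=C(C)C)cc2C=O | intermediate
13 | (3S)-3-(2-hydroxy-4-methoxyphenyl)-7-methoxy-6-(3-methylbut-2-en-1-yl)-2,3-dihydro-4H-chromen-4-one | COc1ccc([C@H]2COc3cc(OC)c(CC=C(C)C)cc3C2=O)c(O)c1 | target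

Total step count: 9. Longest linear sequence: 7 (steps 3–9 from paeonol, or steps 1, 2 and 5–9 from 1).

**Steps most likely to fail**

1. **Step 9.**
   - The methide may tautomerise to the vinylphenol enol ether or oligomerise before the acyl anion carbon reaches it. The new C3–H centre may also racemise in the fluoride/acetate medium.
   - The fallback uses known chemistry only. It sets out from 8 and comes back at 13.
   - An achiral triazolium salt with DBU in THF closes the same ring by the intramolecular crossed aldehyde–ketone benzoin reaction. This gives the racemic 3-hydroxyisoflavanone silyl ether F1.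
   - SOCl2 in pyridine at 0 °C dehydrates it to the isoflavone silyl ether F2.
   - Asymmetric transfer hydrogenation with RuCl[(S,S)-TsDPEN](p-cymene) in HCO2H/Et3N first saturates C2=C3. It then reduces the configurationally labile ketone with dynamic kinetic resolution to the cis-(3S,4S)-isoflavan-4-ol silyl ether F3.
   - Dess–Martin periodinane in CH2Cl2 reoxidises C4 without touching C3 and gives the (3S)-isoflavanone silyl ether F4.
   - HF·pyridine in THF at 0 °C, an acidic and non-enolising medium, then frees the 2'-OH to give 13.

2. **Step 5.**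
   - The product may undergo base-induced intramolecular aldol condensation of its aryloxy ketone onto the ring-A aldehyde (Rap–Stoermer-type benzofuran formation).
   - The fallback sets out from 4 and comes back at 9. It removes the aldol acceptor before the ether is made.
   - NaBH4 in MeOH reduces 4 to the salicyl alcohol F5.
   - Its phenol alone is alkylated by 7 with K2CO3 in acetone to give the keto alcohol F6.
   - NaBH4 then reduces the remaining ketone to diol 9.

3. **Step 2.**
   - Prenyl transfer may occur with allylic transposition to the reverse-prenyl isomer, or protodeiodination may compete.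
   - The fallback sets out from 2 and comes back at 4.
   - Stille coupling with allyltributylstannane, whose two allyl termini are equivalent, gives the 5-allyl aldehyde F7.
   - Cross metathesis with excess 2-methylbut-2-ene and second-generation Grubbs catalyst in CH2Cl2 converts the allyl group into the prenyl group of 4.

**Further compounds**
F1 | step 9 | rac-3-[2-(tert-butyldimethylsilyloxy)-4-methoxyphenyl]-3-hydroxy-7-methoxy-6-(3-methylbut-2-en-1-yl)chroman-4-one | COc1ccc(C2(O)COc3cc(OC)c(CC=C(C)C)cc3C2=O)c(O[Si](C)(C)C(C)(C)C)c1
F2 | step 9 | 3-[2-(tert-butyldimethylsilyloxy)-4-methoxyphenyl]-7-methoxy-6-(3-methylbut-2-en-1-yl)-4H-chromen-4-one | COc1ccc(-c2coc3cc(OC)c(CC=C(C)C)cc3c2=O)c(O[Si](C)(C)C(C)(C)C)c1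
F3 | step 9 | (3S,4S)-3-[2-(tert-butyldimethylsilyloxy)-4-methoxyphenyl]-7-methoxy-6-(3-methylbut-2-en-1-yl)chroman-4-ol (cis) | COc1ccc([C@H]2COc3cc(OC)c(CC=C(C)C)cc3[C@H]2O)c(O[Si](C)(C)C(C)(C)C)c1
F4 | step 9 | (3S)-3-[2-(tert-butyldimethylsilyloxy)-4-methoxyphenyl]-7-methoxy-6-(3-methylbut-2-en-1-yl)chroman-4-one | COc1ccc([C@H]2COc3cc(OC)c(CC=C(C)C)cc3C2=O)c(O[Si](C)(C)C(C)(C)C)c1
F5 | step 5 | 2-(hydroxymethyl)-5-methoxy-4-(3-methylbut-2-en-1-yl)phenol | COc1cc(O)c(CO)cc1CC=C(C)C
F6 | step 5 | 1-[2-(tert-butyldimethylsilyloxy)-4-methoxyphenyl]-2-[2-(hydroxymethyl)-5-methoxy-4-(3-methylbut-2-en-1-yl)phenoxy]ethan-1-one | COc1ccc(C(=O)COc2cc(OC)c(CC=C(C)C)cc2CO)c(O[Si](C)(C)C(C)(C)C)c1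
F7 | step 2 | 2-hydroxy-4-methoxy-5-(prop-2-en-1-yl)benzaldehyde | COc1cc(O)c(C=O)cc1CC=C
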